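**Assumptions.** The SMILES has no stereocentre and no stereogenic double bond, so the target is achiral and there is no enantiomer to select or configuration to set. Compound 1 is treated as a catalogue chemical (CAS 4707-46-4). If it is unavailable, it is one step from the bulk fragrance chemical methyl atratate (conc. H2SO4, rt).

## Retrosynthetic overview
1. The route never couples two benzenoid halves through the hindered ArCO–OAr bond, which is the usual acid + phenol disconnection.
2. The CH2OH carbon comes off last, by a retro boron-templated ortho C–H hydroxymethylation. C3 of ring A is the only free position ortho to a free phenol in the whole depside. This leads back to the allyl ester of obtusatic acid.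
3. Ring A is disconnected by retro-[4+2] into an aryl but-2-ynoate and Brassard's diene. One step sets 2-OH, 4-OMe and 6-Me and creates the depside.
4. The aryl butynoate comes from an unhindered acylation of the 4-OH of allyl 3-methylorsellinate.
5. Ring order: ring B is bought, ring A is made by Diels–Alder/aromatisation, and a temporary 1,3,2-dioxaborin ring is formed and then removed.

## Forward route

**Step 1**
Reactants: 1, 2,4-dihydroxy-3,6-dimethylbenzoic acid; 2, allyl bromide
Product: 3, allyl 2,4-dihydroxy-3,6-dimethylbenzoate
Conditions: KHCO3 (1.2 equiv), allyl bromide (1.1 equiv), DMF, rt, 16 h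
Reagents that add atoms: allyl bromide, C=CCBr
Why: This is an SN2 O-alkylation of the carboxylate, in which bicarbonate ionises only the CO2H and not the phenols, and room temperature avoids decarboxylation of the electron-rich salicylic acid.

**Step 2**
Reactants: 3; 4, but-2-ynoic acid
Product: 5, allyl 4-(but-2-ynoyloxy)-2-hydroxy-3,6-dimethylbenzoate
Conditions: DCC (1.1 equiv), DMAP (5 mol %), CH2Cl2, 0 °C to rt
Reagents that add atoms: but-2-ynoic acid, CC#CC(=O)O
Why: In this Steglich esterification the small linear acyl donor reacts only at the free 4-OH, because the 2-OH is hydrogen-bonded to the ester carbonyl and flanked on both sides, and low DMAP loading at 0 °C suppresses ynoate-to-allenoate isomerisation.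

**Step 3**
Reactants: 6, methyl acetoacetate; 7, trimethyl orthoformate
Product: 8, methyl (E)-3-methoxybut-2-enoate
Conditions: HC(OMe)3 (1.1 equiv), cat. conc. H2SO4, rt, 24 h; distil
Reagents that add atoms: trimethyl orthoformate, COC(OC)OC
Why: Acid-catalysed ketalisation followed by loss of MeOH gives the conjugated, thermodynamically preferred E enol ether.

**Step 4**
Reactants: 8; 9, chlorotrimethylsilane
Product: 10, 1,3-dimethoxy-1-(trimethylsilyloxy)buta-1,3-diene (Brassard's diene; the C1=C2 geometry is irrelevant because C1 becomes an arene carbon)
Conditions: LDA (1.1 equiv), THF, −78 °C; TMSCl (1.3 equiv), −78 °C to rt; pentane filtration, Kugelrohr distillation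
Reagents that add atoms: TMSCl, C[Si](C)(C)Cl
Why: LDA γ-deprotonates the vinylogous carbonate to the extended dienolate, which the hard silicon electrophile traps on oxygen to give the vinylketene acetal.

**Step 5 (key step)**
Reactants: 5; 10
Product: 11, allyl 2-hydroxy-4-[(2-hydroxy-4-methoxy-6-methylbenzoyl)oxy]-3,6-dimethylbenzoate (allyl obtusatate)
Conditions: 10 (3.5 equiv in two portions; the first equivalent also transiently O-silylates the 2'-OH), PhMe (1 M), 120 °C, sealed tube, 36 h; then 1 M HCl/THF, rt, 1 h
Reagents that add atoms: Brassard's diene 10, C=C(OC)C=C(OC)O[Si](C)(C)C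
Why: In this normal-electron-demand Diels–Alder reaction of a vinylketene acetal with an acetylenic ester, the nucleophilic C4 of the diene bonds to the methyl-bearing β-carbon of the activated aryl ynoate and C1 bonds to the α-carbon, and acidic collapse of the C1 (OMe)(OTMS) ketal (loss of MeOH and TMS) with tautomerisation gives the 2-OH/4-OMe/6-Me benzoate, so ring A and the hindered depside ester arise together without base.

**Step 6 (second key step)**
Reactants: 11; 12, phenylboronic acid; 13, paraformaldehyde
Product: 14, allyl 2-hydroxy-4-[(5-methoxy-7-methyl-2-phenyl-4H-1,3,2-benzodioxaborin-8-yl)carbonyloxy]-3,6-dimethylbenzoate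
Conditions: PhB(OH)2 (2.5 equiv), (CH2O)n (10 equiv), EtCO2H (0.4 equiv), PhMe, reflux, Dean–Stark, 16–24 h
Reagents that add atoms: phenylboronic acid, OB(O)c1ccccc1; paraformaldehyde (as formaldehyde), C=O
Why: In the Nagata ortho-specific hydroxymethylation the aryloxyboronate binds CH2O and delivers it through a six-membered transition state to an ortho carbon only; ring A C3 (activated by o-OH, o-OMe and p-Me) is the only open ortho site because both positions next to the ring B 2'-OH are blocked, and the product is held as the cyclic boronate, which prevents o-quinone methide and diarylmethane chemistry.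

**Step 7**
Reactants: 14
Product: 15, allyl 2-hydroxy-4-{[2-hydroxy-3-(hydroxymethyl)-4-methoxy-6-methylbenzoyl]oxy}-3,6-dimethylbenzoate
Conditions: 30% aq. H2O2 (5 equiv), THF, pH 7 buffer, 0 °C to rt, 1–2 h; Na2S2O3 quench
Reagents that add atoms: none
Why: In this oxidative deboronation, hydroperoxide adds to the Lewis-acidic boron, a 1,2-phenyl shift gives a borate, and hydrolysis frees the phenol and benzylic alcohol at neutral pH, leaving the depside, the allyl ester and the acid-sensitive salicyl alcohol intact.

**Step 8**
Reactants: 15
Product: 16, 3α-hydroxybarbatic acid (2-hydroxy-4-{[2-hydroxy-3-(hydroxymethyl)-4-methoxy-6-methylbenzoyl]oxy}-3,6-dimethylbenzoic acid)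
Conditions: Pd(PPh3)4 (5 mol %), PhSiH3 (2 equiv), CH2Cl2, rt, 30 min; mild aqueous work-up at pH 3, then crystallisation
Reagents that add atoms: none
Why: This Tsuji–Trost type deallylation ionises only the allyl ester to π-allyl-Pd, the silane reduces that to propene, and the neutral, non-nucleophilic, non-hydrogenolytic conditions spare the aryl ester and the electron-rich benzylic alcohol that H2/Pd or acid could destroy.

## Compound list
1 | 2,4-dihydroxy-3,6-dimethylbenzoic acid | Cc1cc(O)c(C)c(O)c1C(=O)O | starting material
2 | allyl bromide | C=CCBr | starting material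
3 | allyl 2,4-dihydroxy-3,6-dimethylbenzoate | Cc1cc(O)c(C)c(O)c1C(=O)OCC=C | intermediate
4 | but-2-ynoic acid | CC#CC(=O)O | starting material
5 | allyl 4-(but-2-ynoyloxy)-2-hydroxy-3,6-dimethylbenzoate | CC#CC(=O)Oc1cc(C)c(C(=O)OCC=C)c(O)c1C | intermediate
6 | methyl acetoacetate | CC(=O)CC(=O)OC | starting material
7 | trimethyl orthoformate | COC(OC)OC | starting material
8 | methyl (E)-3-methoxybut-2-enoate | CO/C(C)=C/C(=O)OC | intermediate
9 | chlorotrimethylsilane | C[Si](C)(C)Cl | starting material
10 | 1,3-dimethoxy-1-(trimethylsilyloxy)buta-1,3-diene | C=C(OC)C=C(OC)O[Si](C)(C)C | intermediate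
11 | allyl obtusatate | COc1cc(C)c(C(=O)Oc2cc(C)c(C(=O)OCC=C)c(O)c2C)c(O)c1 | intermediate
12 | phenylboronic acid | OB(O)c1ccccc1 | starting material
13 | paraformaldehyde (monomer shown) | C=O | starting material
14 | 2-phenyl-1,3,2-benzodioxaborin of 15 | COc1cc(C)c(C(=O)Oc3cc(C)c(C(=O)OCC=C)c(O)c3C)c2OB(c4ccccc4)OCc12 | intermediate
15 | allyl 3α-hydroxybarbatate | COc1cc(C)c(C(=O)Oc2cc(C)c(C(=O)OCC=C)c(O)c2C)c(O)c1CO | intermediate
16 | 3α-hydroxybarbatic acid (achiral) | COc1cc(C)c(C(=O)Oc2cc(C)c(C(=O)O)c(O)c2C)c(O)c1CO | target

## Totals
- Total steps: 8.
- Longest linear sequence: 6 (steps 1, 2, 5, 6, 7, 8; the diene branch 3, 4, 5–8 is also 6).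

## Steps most likely to fail

**1. Step 5.**
- Risks: the β-methyl ynoate may be sluggish, and the acyclic ketene acetal can be protonated or undergo O-to-C silyl shift at 120 °C. Some 2-O-methyl ether may form by loss of TMSOH; BCl3 would converge that by-product to 11.
- Fallback: switch to an Alder–Rickert construction. Heat 5 neat at 160 °C with the locked s-cis diene 1,3-bis(trimethylsilyloxy)-5,5-dimethylcyclohexa-1,3-diene (from dimedone, TMSOTf/Et3N). Diels–Alder followed by retro-Diels–Alder loss of isobutene gives the 2,4-dihydroxy depside. A selective Mitsunobu 4-O-methylation (MeOH, PPh3, DIAD) then rejoins the route at 11, at the cost of one extra step.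

**2. Step 6.**
- Risk: the chelated, ester-bearing 2-OH may engage boron poorly, so the reaction could be slow.
- Fallback: take a redox detour instead of direct hydroxymethylation. Rieche formylation (Cl2CHOMe, TiCl4, CH2Cl2, −78 to 0 °C, titanium phenolate directing to C3) gives the allyl ester of baeomycesic acid. NaBH4 reduction at 0 °C then gives 15 directly, replacing steps 6 and 7.

**3. Step 8.**
- Risks: the fragile salicyl alcohol is already exposed, stray π-allyl species could O-allylate a phenol, and the free acid may suffer isolation losses.
- Fallback: reorder so that nothing follows the unveiling of the benzylic alcohol. Deallylate 11 to obtusatic acid first. Then run the boron-templated hydroxymethylation on the free acid with at least 3 equiv of PhB(OH)2, which reversibly masks the ring B salicylic acid as its cyclic acyloxyboronate. A single neutral H2O2 work-up releases the target as the last operation.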